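Atoms carry 1H-isochromene numbers. The carbocycle is disconnected at C4a–C8a and C6–C7 into two three-carbon pieces. The plan exploits three features: C8a is the α-carbon of the acetyl ketone, C4a is the β-carbon of the C4a=C5–C6=O enone, and C6(=O)–C7(OH)Me is an α-ketol. With C8 held temporarily as a ketone, C8a becomes a soft 1,3-diketone carbon. In one flask, triketone 7 adds enantioselectively to silyl diynal 10 (C4a–C8a, quaternary C8a), and a carbene catalyst then converts the new aldehyde (C6) into an acyl anion that closes on the C7 ketone. Sonogashira coupling, pyran closure, chlorination and C8 reduction complete the target.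

Key step: step 6

Remark: polycarbonyl compounds 6, 7 and 11 are written as keto tautomers, and the cinchona catalyst in step 6 is taken as the pseudo-enantiomer that gives the (R)-configured adduct 11.

Step 1
Reactants: 1 3,3-dimethoxybutan-2-one
Product: 3 5-hydroxy-2,2-dimethoxypentan-3-one, via lithium enolate 2 (not isolated)
Conditions: LDA, THF, −78 °C; then monomeric CH2O (cracked paraformaldehyde), −78 → −40 °C; aq. NH4Cl
Reagents that add atoms: formaldehyde C=O
Why: Only the methyl group of 1 is enolisable (the other α-carbon is the ketal carbon), so a single enolate forms and its aldol addition to formaldehyde should give the β-hydroxy ketone (enolate hydroxymethylation).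

Step 2
Reactants: 3 5-hydroxy-2,2-dimethoxypentan-3-one
Product: 4 5-{[tert-butyl(diphenyl)silyl]oxy}-2,2-dimethoxypentan-3-one
Conditions: TBDPSCl, imidazole, CH2Cl2, 0 °C → rt
Reagents that add atoms: tert-butyl(chloro)diphenylsilane CC(C)(C)[Si](Cl)(c1ccccc1)c1ccccc1
Why: Standard silylation of a primary alcohol; the TBDPS ether is chosen because it should survive the later cold aqueous-acid ketal hydrolysis and the alkynylsilane cleavage.

Step 3
Reactants: 4 5-{[tert-butyl(diphenyl)silyl]oxy}-2,2-dimethoxypentan-3-one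
Product: 6 3-({[tert-butyl(diphenyl)silyl]oxy}methyl)-5,5-dimethoxyhexane-2,4-dione, via lithium enolate 5 (not isolated)
Conditions: LDA (2.2 equiv), THF, −78 °C; then 1-acetyl-1H-benzotriazole, −78 → 0 °C; aq. NH4Cl
Reagents that add atoms: 1-acetyl-1H-benzotriazole CC(=O)n1nnc2ccccc12
Why: C4 is the only enolisable position of 4, and lithium enolates are C-acylated by N-acylbenzotriazoles to 1,3-diketones (Claisen-type acylation), the second equivalent of base holding the product as its diketonate.

Step 4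
Reactants: 6 3-({[tert-butyl(diphenyl)silyl]oxy}methyl)-5,5-dimethoxyhexane-2,4-dione
Product: 7 3-({[tert-butyl(diphenyl)silyl]oxy}methyl)hexane-2,4,5-trione
Conditions: TFA/H2O (9:1), CH2Cl2, 0 °C
Reagents that add atoms: water O
Why: Acid hydrolysis of the dimethyl ketal unmasks the future C7 ketone next to the 2-substituted 1,3-diketone, and a primary TBDPS ether should tolerate brief cold aqueous TFA.

Step 5
Reactants: 8 1,4-bis(trimethylsilyl)buta-1,3-diyne
Product: 10 5-(trimethylsilyl)penta-2,4-diynal, via lithium diynide 9 (not isolated)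
Conditions: MeLi·LiBr, THF, 0 °C → rt; then DMF, −78 → 0 °C; inverse quench into aq. KH2PO4
Reagents that add atoms: N,N-dimethylformamide CN(C)C=O
Why: Methyllithium cleaves one C(sp)–Si bond to the lithium diynide, which DMF formylates (Bouveault-type formylation), with a buffered inverse quench to spare the ynal.

Step 6
Reactants: 7 3-({[tert-butyl(diphenyl)silyl]oxy}methyl)hexane-2,4,5-trione; 10 5-(trimethylsilyl)penta-2,4-diynal
Product: 12 (2S,6R)-6-acetyl-6-({[tert-butyl(diphenyl)silyl]oxy}methyl)-2-hydroxy-2-methyl-5-[(trimethylsilyl)ethynyl]cyclohex-4-ene-1,3-dione (2-OH cis to the 6-acetyl group), via Michael adduct 11 (not isolated)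
Conditions: cinchona-derived bifunctional squaramide (10 mol %), toluene, 4 Å MS, −40 °C; then 2-(pentafluorophenyl)-6,7-dihydro-5H-pyrrolo[2,1-c][1,2,4]triazolium tetrafluoroborate (15 mol %), iPr2NEt (15 mol %), 23 °C
Reagents that add atoms: none
Why: Under the bifunctional squaramide the hydrogen-bonded enolate of the 1,3-diketone in 7 (C8a between the acetyl and the temporary C8 ketone) adds 1,4 and anti to ynal 10, which forms C4a–C8a and gives enal 11 with the formyl group cis to C8a, while the silyl group blocks 1,6-addition. The triazolylidene then adds to the aldehyde, and the Breslow intermediate (C6 acyl-anion equivalent) attacks the C7 ketone of the vicinal diketone and releases the carbene, which forms C6–C7 as an α-ketol. The closest known reactions are the amine/carbene relay Michael–crossed-benzoin annulation of 1,3-diketones with enals and the intramolecular aldehyde–ketone benzoin reaction. The carbocycle closes in a 6-exo-trig (enol-exo) addition to the C7 carbonyl. C8a is set by the catalyst through face discrimination of the chelated Z-enolate, and C7 is set by the substrate, because CH2OTBDPS sits pseudo-equatorial and the forming C7–O bond sits pseudo-axial (avoiding eclipse with the C8 carbonyl) on the side of the smaller pseudo-axial acetyl group, so the 7-OH should end cis to the acetyl. The step needs closure on C7 rather than C8 or the acetyl carbonyl (C7 is the least hindered and most electrophilic carbonyl, attack on C8 would join two fully substituted carbons, and the reversible benzoin should funnel to the less strained six-membered ketol) and acyl-anion rather than homoenolate reactivity (N-C6F5 triazolium, fully substituted β-carbon).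

Step 7
Reactants: 12 (2S,6R)-6-acetyl-6-({[tert-butyl(diphenyl)silyl]oxy}methyl)-2-hydroxy-2-methyl-5-[(trimethylsilyl)ethynyl]cyclohex-4-ene-1,3-dione
Product: 13 (2S,6R)-6-acetyl-6-({[tert-butyl(diphenyl)silyl]oxy}methyl)-5-ethynyl-2-hydroxy-2-methylcyclohex-4-ene-1,3-dione
Conditions: AgNO3 (10 mol %), acetone/H2O, rt, dark
Reagents that add atoms: none
Why: Silver(I)-catalysed protodesilylation should cleave only the C(sp)–SiMe3 bond under neutral conditions, leaving the O–TBDPS ether and the base-sensitive non-enolisable β-diketone untouched.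

Step 8
Reactants: 14 (S)-2-methylbutan-1-ol
Product: 15 (S)-2-methylbutanal
Conditions: TEMPO (1 mol %), KBr (cat.), NaOCl, NaHCO3, CH2Cl2/H2O, 0 °C; dried CH2Cl2 solution used directly
Reagents that add atoms: none
Why: Cold TEMPO/bleach oxidation should give the α-branched aldehyde without epimerising the adjacent stereocentre, and the volatile aldehyde is used in solution.

Step 9
Reactants: 15 (S)-2-methylbutanal
Product: 16 ethyl (2E,4S)-2,4-dimethylhex-2-enoate
Conditions: Ph3P=C(CH3)CO2Et, CH2Cl2, 0 °C → rt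
Reagents that add atoms: ethyl 2-(triphenyl-λ5-phosphanylidene)propanoate CCOC(=O)C(C)=P(c1ccccc1)(c1ccccc1)c1ccccc1
Why: Wittig olefination with the stabilised α-methyl ylide should give the (E)-trisubstituted enoate under mild conditions that keep the stereocentre intact.

Step 10
Reactants: 16 ethyl (2E,4S)-2,4-dimethylhex-2-enoate
Product: 17 (2E,4S)-2,4-dimethylhex-2-en-1-ol
Conditions: DIBAL-H (2.2 equiv), CH2Cl2, −78 °C; Rochelle salt work-up
Reagents that add atoms: none
Why: DIBAL-H reduces the conjugated ester 1,2 to the allylic alcohol.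

Step 11
Reactants: 17 (2E,4S)-2,4-dimethylhex-2-en-1-ol
Product: 18 (2E,4S)-2,4-dimethylhex-2-enal
Conditions: MnO2, CH2Cl2, rt
Reagents that add atoms: none
Why: MnO2 oxidises the allylic alcohol selectively to the enal without touching the alkene geometry or the stereocentre.

Step 12
Reactants: 18 (2E,4S)-2,4-dimethylhex-2-enal
Product: 19 (1E,3E,5S)-1-iodo-3,5-dimethylhepta-1,3-diene
Conditions: CrCl2, CHI3, THF, 0 °C
Reagents that add atoms: iodoform IC(I)I
Why: Takai olefination should homologate the aldehyde to the (E)-vinyl iodide.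

Step 13
Reactants: 13 (2S,6R)-6-acetyl-6-({[tert-butyl(diphenyl)silyl]oxy}methyl)-5-ethynyl-2-hydroxy-2-methylcyclohex-4-ene-1,3-dione; 19 (1E,3E,5S)-1-iodo-3,5-dimethylhepta-1,3-diene
Product: 20 (2S,6R)-6-acetyl-6-({[tert-butyl(diphenyl)silyl]oxy}methyl)-5-[(3E,5E,7S)-5,7-dimethylnona-3,5-dien-1-yn-1-yl]-2-hydroxy-2-methylcyclohex-4-ene-1,3-dione
Conditions: Pd(PPh3)4 (5 mol %), CuI (10 mol %), Et3N, THF, rt
Reagents that add atoms: none
Why: Sonogashira coupling joins the terminal alkyne to the vinyl iodide with retention of the (E)-geometry, and a tertiary amine base avoids conjugate addition to the ethynyl enone.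

Step 14
Reactants: 20 (2S,6R)-6-acetyl-6-({[tert-butyl(diphenyl)silyl]oxy}methyl)-5-[(3E,5E,7S)-5,7-dimethylnona-3,5-dien-1-yn-1-yl]-2-hydroxy-2-methylcyclohex-4-ene-1,3-dione
Product: 22 (7S,8aR)-8a-acetyl-3-[(1E,3E,5S)-3,5-dimethylhepta-1,3-dien-1-yl]-7-hydroxy-7-methyl-1H-isochromene-6,8(7H,8aH)-dione, via hydroxy enynone 21 (not isolated)
Conditions: HF·pyridine, THF/pyridine, 0 °C → rt; work-up; then Ph3PAuNTf2 (5 mol %), CH2Cl2, rt
Reagents that add atoms: none
Why: Fluoride cleaves the Si–O bond and the freed C1 hydroxyl adds to the alkyne carbon δ to the C6 carbonyl (π-acid-catalysed 6-endo-dig hydroalkoxylation) to close the pyran as a vinylogous ester, the non-basic conditions avoiding retro-aldol loss of formaldehyde.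

Step 15
Reactants: 22 (7S,8aR)-8a-acetyl-3-[(1E,3E,5S)-3,5-dimethylhepta-1,3-dien-1-yl]-7-hydroxy-7-methyl-1H-isochromene-6,8(7H,8aH)-dione
Product: 23 (7R,8aR)-8a-acetyl-5-chloro-3-[(1E,3E,5S)-3,5-dimethylhepta-1,3-dien-1-yl]-7-hydroxy-7-methyl-1H-isochromene-6,8(7H,8aH)-dione
Conditions: NCS (1.05 equiv), MeCN, 0 °C, dark
Reagents that add atoms: N-chlorosuccinimide O=C1CCC(=O)N1Cl
Why: C5 is the α-carbon of the doubly vinylogous ester O2–C3=C4–C4a=C5–C6=O and its most nucleophilic position, so NCS should chlorinate there (electrophilic halogenation of a vinylogous ester).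

Step 16
Reactants: 23 (7R,8aR)-8a-acetyl-5-chloro-3-[(1E,3E,5S)-3,5-dimethylhepta-1,3-dien-1-yl]-7-hydroxy-7-methyl-1H-isochromene-6,8(7H,8aH)-dione
Product: 24 (7R,8R,8aS)-8a-acetyl-5-chloro-3-[(1E,3E,5S)-3,5-dimethylhepta-1,3-dien-1-yl]-7,8-dihydroxy-7-methyl-1,7,8,8a-tetrahydro-6H-isochromen-6-one
Conditions: NaBH4 (1 equiv), MeOH/THF, −78 °C
Reagents that add atoms: none
Why: The C6 vinylogous ester is deactivated and the C8 ring ketone is activated by the adjacent hydroxyl, and hydride should attack C8 from the face opposite the syn-pseudo-axial 7-OH and 8a-acetyl groups (held so by the ring fusion), giving the all-cis 8R alcohol (substrate-controlled borohydride reduction).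

Compound list
1 | 3,3-dimethoxybutan-2-one | CC(=O)C(C)(OC)OC | starting material
2 | lithium 3,3-dimethoxybut-1-en-2-olate | [Li+].C=C([O-])C(C)(OC)OC | intermediate (not isolated)
3 | 5-hydroxy-2,2-dimethoxypentan-3-one | CC(OC)(OC)C(=O)CCO | intermediate
4 | 5-{[tert-butyl(diphenyl)silyl]oxy}-2,2-dimethoxypentan-3-one | CC(OC)(OC)C(=O)CCO[Si](c1ccccc1)(c1ccccc1)C(C)(C)C | intermediate
5 | lithium enolate of 4 (C3–C4 enolate) | [Li+].CC(OC)(OC)C([O-])=CCO[Si](c1ccccc1)(c1ccccc1)C(C)(C)C | intermediate (not isolated)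
6 | 3-({[tert-butyl(diphenyl)silyl]oxy}methyl)-5,5-dimethoxyhexane-2,4-dione | CC(=O)C(CO[Si](c1ccccc1)(c1ccccc1)C(C)(C)C)C(=O)C(C)(OC)OC | intermediate
7 | 3-({[tert-butyl(diphenyl)silyl]oxy}methyl)hexane-2,4,5-trione | CC(=O)C(CO[Si](c1ccccc1)(c1ccccc1)C(C)(C)C)C(=O)C(C)=O | intermediate
8 | 1,4-bis(trimethylsilyl)buta-1,3-diyne | C[Si](C)(C)C#CC#C[Si](C)(C)C | starting material
9 | [4-(trimethylsilyl)buta-1,3-diyn-1-yl]lithium | [Li+].[C-]#CC#C[Si](C)(C)C | intermediate (not isolated)
10 | 5-(trimethylsilyl)penta-2,4-diynal | C[Si](C)(C)C#CC#CC=O | intermediate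
11 | (2E,4R)-4-acetyl-4-({[tert-butyl(diphenyl)silyl]oxy}methyl)-5,6-dioxo-3-[(trimethylsilyl)ethynyl]hept-2-enal (formyl cis to the quaternary carbon) | C[Si](C)(C)C#C/C(=C/C=O)[C@](C(C)=O)(CO[Si](c1ccccc1)(c1ccccc1)C(C)(C)C)C(=O)C(C)=O | intermediate (not isolated)
12 | (2S,6R)-6-acetyl-6-({[tert-butyl(diphenyl)silyl]oxy}methyl)-2-hydroxy-2-methyl-5-[(trimethylsilyl)ethynyl]cyclohex-4-ene-1,3-dione | C[Si](C)(C)C#CC1=CC(=O)[C@](C)(O)C(=O)[C@@]1(C(C)=O)CO[Si](c1ccccc1)(c1ccccc1)C(C)(C)C | intermediate
13 | (2S,6R)-6-acetyl-6-({[tert-butyl(diphenyl)silyl]oxy}methyl)-5-ethynyl-2-hydroxy-2-methylcyclohex-4-ene-1,3-dione | C#CC1=CC(=O)[C@](C)(O)C(=O)[C@@]1(C(C)=O)CO[Si](c1ccccc1)(c1ccccc1)C(C)(C)C | intermediate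
14 | (S)-2-methylbutan-1-ol | CC[C@H](C)CO | starting material
15 | (S)-2-methylbutanal | CC[C@H](C)C=O | intermediate
16 | ethyl (2E,4S)-2,4-dimethylhex-2-enoate | CC[C@H](C)/C=C(C)/C(=O)OCC | intermediate
17 | (2E,4S)-2,4-dimethylhex-2-en-1-ol | CC[C@H](C)/C=C(C)/CO | intermediate
18 | (2E,4S)-2,4-dimethylhex-2-enal | CC[C@H](C)/C=C(C)/C=O | intermediate
19 | (1E,3E,5S)-1-iodo-3,5-dimethylhepta-1,3-diene | CC[C@H](C)/C=C(C)/C=C/I | intermediate
20 | (2S,6R)-6-acetyl-6-({[tert-butyl(diphenyl)silyl]oxy}methyl)-5-[(3E,5E,7S)-5,7-dimethylnona-3,5-dien-1-yn-1-yl]-2-hydroxy-2-methylcyclohex-4-ene-1,3-dione | CC[C@H](C)/C=C(C)/C=C/C#CC1=CC(=O)[C@](C)(O)C(=O)[C@@]1(C(C)=O)CO[Si](c1ccccc1)(c1ccccc1)C(C)(C)C | intermediate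
21 | (2S,6R)-6-acetyl-5-[(3E,5E,7S)-5,7-dimethylnona-3,5-dien-1-yn-1-yl]-2-hydroxy-6-(hydroxymethyl)-2-methylcyclohex-4-ene-1,3-dione | CC[C@H](C)/C=C(C)/C=C/C#CC1=CC(=O)[C@](C)(O)C(=O)[C@@]1(C(C)=O)CO | intermediate (not isolated)
22 | (7S,8aR)-8a-acetyl-3-[(1E,3E,5S)-3,5-dimethylhepta-1,3-dien-1-yl]-7-hydroxy-7-methyl-1H-isochromene-6,8(7H,8aH)-dione | CC[C@H](C)/C=C(C)/C=C/C1=CC2=CC(=O)[C@](C)(O)C(=O)[C@@]2(C(C)=O)CO1 | intermediate
23 | (7R,8aR)-8a-acetyl-5-chloro-3-[(1E,3E,5S)-3,5-dimethylhepta-1,3-dien-1-yl]-7-hydroxy-7-methyl-1H-isochromene-6,8(7H,8aH)-dione | CC[C@H](C)/C=C(C)/C=C/C1=CC2=C(Cl)C(=O)[C@](C)(O)C(=O)[C@@]2(C(C)=O)CO1 | intermediate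
24 | (7R,8R,8aS)-8a-acetyl-5-chloro-3-[(1E,3E,5S)-3,5-dimethylhepta-1,3-dien-1-yl]-7,8-dihydroxy-7-methyl-1,7,8,8a-tetrahydro-6H-isochromen-6-one (7-OH, 8-OH and 8a-acetyl on one face) | CC[C@H](C)/C=C(C)/C=C/C1=CC2=C(Cl)C(=O)[C@](C)(O)[C@H](O)[C@@]2(C(C)=O)CO1 | target

Total step count: 16.
Longest linear sequence: 10 steps (1 → 3 → 4 → 6 → 7 → 12 → 13 → 20 → 22 → 23 → 24; steps 1–4, 6, 7, 13–16).

Steps most likely to fail

1. Step 6. The acyl-anion equivalent may close on the wrong carbonyl (5-exo onto C8 or onto the acetyl group) or react as a homoenolate, and face control in the conjugate addition may be incomplete. The fallback sets out from 11, isolated after the first stage, and returns at 12. The carbene-catalysed benzoin is allowed to take the 5-exo course onto the diketone carbonyl next to the quaternary centre, the closure known for Michael adducts of 1,3-diketones, which gives 4,5-diacetyl-4-({[tert-butyl(diphenyl)silyl]oxy}methyl)-5-hydroxy-3-[(trimethylsilyl)ethynyl]cyclopent-2-en-1-one F1. A Lewis-acid-promoted α-ketol rearrangement (BF3·OEt2 or Al(OiPr)3, CH2Cl2) then shifts the ring acyl carbon from the carbinol carbon to the neighbouring acetyl carbon. This ring expansion forms the C6–C7 bond and should give the less congested six-membered ketol 12; the C7 configuration obtained this way would have to be checked.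

2. Step 16. Hydride may be delivered to the acetyl carbonyl as well as, or instead of, C8. The fallback sets out from 23 and returns at 24. Both ketones are reduced with excess NaBH4 (the vinylogous ester C6 stays) to the 8a-(1-hydroxyethyl) analogue of 24 F2. Then only the less hindered exocyclic carbinol is oxidised back to the acetyl group with a sterically sensitive oxoammonium system (TEMPO/PhI(OAc)2, CH2Cl2). The C8 carbinol, flanked by two fully substituted carbons, should be left untouched.

3. Step 15. Electrophilic chlorine may attack C4 or the dienyl side chain in competition with C5. The fallback sets out from 12 and returns at 23, chlorinating before the diene is present. HF·pyridine followed by π-acid- or phosphine-catalysed 6-endo closure of the freed alcohol onto the silyl alkyne gives 8a-acetyl-7-hydroxy-7-methyl-3-(trimethylsilyl)-1H-isochromene-6,8(7H,8aH)-dione F3. NCS can then only reach C5 and gives 8a-acetyl-5-chloro-7-hydroxy-7-methyl-3-(trimethylsilyl)-1H-isochromene-6,8(7H,8aH)-dione F4. Ipso-iododesilylation with NIS gives 8a-acetyl-5-chloro-7-hydroxy-3-iodo-7-methyl-1H-isochromene-6,8(7H,8aH)-dione F5. Stille coupling (Pd2(dba)3, AsPh3, CuI, DMF) with tributyl[(1E,3E,5S)-3,5-dimethylhepta-1,3-dien-1-yl]stannane F6, made from 19 by iodine–lithium exchange (t-BuLi, Et2O, −78 °C) and Bu3SnCl, then gives 23.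

Further compounds
F1 | step 6 | 4,5-diacetyl-4-({[tert-butyl(diphenyl)silyl]oxy}methyl)-5-hydroxy-3-[(trimethylsilyl)ethynyl]cyclopent-2-en-1-one (quaternary centre as in 11) | CC(=O)C1(O)C(=O)C=C(C#C[Si](C)(C)C)[C@]1(C(C)=O)CO[Si](c1ccccc1)(c1ccccc1)C(C)(C)C
F2 | step 16 | 5-chloro-3-[(1E,3E,5S)-3,5-dimethylhepta-1,3-dien-1-yl]-7,8-dihydroxy-8a-(1-hydroxyethyl)-7-methyl-1,7,8,8a-tetrahydro-6H-isochromen-6-one (ring stereocentres as in 24, both carbinol epimers) | CC[C@H](C)/C=C(C)/C=C/C1=CC2=C(Cl)C(=O)[C@](C)(O)[C@H](O)[C@@]2(C(C)O)CO1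
F3 | step 15 | 8a-acetyl-7-hydroxy-7-methyl-3-(trimethylsilyl)-1H-isochromene-6,8(7H,8aH)-dione (ring stereocentres as in 22) | C[Si](C)(C)C1=CC2=CC(=O)[C@](C)(O)C(=O)[C@@]2(C(C)=O)CO1
F4 | step 15 | 8a-acetyl-5-chloro-7-hydroxy-7-methyl-3-(trimethylsilyl)-1H-isochromene-6,8(7H,8aH)-dione | C[Si](C)(C)C1=CC2=C(Cl)C(=O)[C@](C)(O)C(=O)[C@@]2(C(C)=O)CO1
F5 | step 15 | 8a-acetyl-5-chloro-7-hydroxy-3-iodo-7-methyl-1H-isochromene-6,8(7H,8aH)-dione | IC1=CC2=C(Cl)C(=O)[C@](C)(O)C(=O)[C@@]2(C(C)=O)CO1
F6 | step 15 | tributyl[(1E,3E,5S)-3,5-dimethylhepta-1,3-dien-1-yl]stannane | CC[C@H](C)/C=C(C)/C=C/[Sn](CCCC)(CCCC)CCCC
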